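**Plan**

1. Retrosynthesis: remove the O8 acyl group (side chain from an (S)-malic-acid-derived ester) and the C15 hydroxyl (allylic oxidation), open the 12,6-lactone at O6–C12, cut the ring bond C7–C8, then the chain bond C6–C7. This leaves an open-chain C8 acid / C6 aldehyde that carries C5 and C10 and comes from (−)-verbenone.
2. Enabling feature: C7 is the β-carbon of the C11(Me)–C12 propionate and lies 1,6 to C8. Written as an (E)-2-methyl-2-enoate it accepts a C8 ketyl radical, so ring C5–C6–C7–C8–C9–C10 closes 6-exo. The closure is placed before the lactone exists, because a planar butenolide acceptor could only give the cis ring fusion.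
3. Forward order: pinane → cyclohexenone (strain-releasing cyclobutane fragmentation) → open chain (the former verbenone bridgehead carbon is excised) → chain joined at C6–C7 by Nozaki–Hiyama–Kishi coupling → cyclohexane by SmI2 closure of C7–C8 → γ-lactone on O6 → O8 ester → C15–OH.
4. Stereochemistry: C5 from verbenone; C10 by cuprate addition anti to the gem-dimethyl bridge; C6 by Felkin–Anh addition; C7 and C8 by the chair transition state of the ring closure; C11 by equilibration of the trans-lactone; C3′ from the chiral pool.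

Key step: step 10

Numbering: elemane numbering of the target is used throughout (ring C5–C6–C7–C8–C9–C10; C1=C2 vinyl and C14 methyl on C10; C4(=C3)–C15 on C5; C11(–C13)–C12 on C7; primes for the acyl side chain).

Assumption: compounds 10 and 19 are taken as purchasable building blocks, and compounds 14–16 are carried as C11 epimer mixtures that step 12 converges.

**Route**

Step 1
Reactants: 1 (1S,5S)-(−)-verbenone; 2 vinylmagnesium bromide
Product: 3 (1S,4R,5R)-4-ethenyl-4,6,6-trimethylbicyclo[3.1.1]heptan-2-one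
Conditions: CH2=CHMgBr, CuI (10 mol %), THF, −40 → 0 °C; then aq. NH4Cl
Reagents that add atoms: none
Why: Copper-catalysed 1,4-addition of the vinyl Grignard reagent to the β-methyl enone creates the quaternary C10, the cuprate attacking from the face opposite the gem-dimethyl bridge, which fixes C10 relative to the bridgehead that becomes C5.

Step 2
Reactants: 3 (1S,4R,5R)-4-ethenyl-4,6,6-trimethylbicyclo[3.1.1]heptan-2-one
Product: 5 (3R,4R)-3-ethenyl-3-methyl-4-(prop-1-en-2-yl)cyclohexan-1-one, via enol acetate 4 (not isolated)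
Conditions: BF3·OEt2, Zn(OAc)2, Ac2O, 0 °C → rt; then K2CO3 (cat.), MeOH, rt
Reagents that add atoms: none
Why: Lewis-acid-promoted cationic fragmentation of the pinan-2-one cleaves the strained cyclobutane bond between the carbonyl α-carbon and the CMe2 carbon, the tertiary cation loses a proton to give the isopropenyl group on C5, and the enol acetate formed is methanolysed to the ketone without touching C5 or C10.

Step 3
Reactants: 5 (3R,4R)-3-ethenyl-3-methyl-4-(prop-1-en-2-yl)cyclohexan-1-one
Product: 6 (4R,5R)-5-ethenyl-5-methyl-4-(prop-1-en-2-yl)cyclohex-2-en-1-one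
Conditions: IBX, DMSO, 65 °C
Reagents that add atoms: none
Why: IBX dehydrogenation of a cyclohexanone to the enone can only place the double bond at C6=C7, because the other α-carbon (C9) is attached to the quaternary C10.

Step 4
Reactants: 6 (4R,5R)-5-ethenyl-5-methyl-4-(prop-1-en-2-yl)cyclohex-2-en-1-one
Product: 7 2,3-epoxide of 6 (4-ethenyl-4-methyl-5-(prop-1-en-2-yl)-7-oxabicyclo[4.1.0]heptan-2-one, oxygen anti to the isopropenyl group)
Conditions: 30% H2O2, NaOH (cat.), MeOH, 0 °C
Reagents that add atoms: hydrogen peroxide, OO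
Why: Weitz–Scheffer nucleophilic epoxidation attacks only the electron-poor enone double bond, expected anti to the C5 substituent, and both epoxide carbons lose their configuration in step 5.

Step 5
Reactants: 7 2,3-epoxide of 6
Product: 8 (3R,4R)-3-ethenyl-4-formyl-3,5-dimethylhex-5-enoic acid
Conditions: H5IO6 (3 equiv), THF/H2O, rt
Reagents that add atoms: periodic acid, OI(O)(O)(O)(O)=O; water, O
Why: Aqueous periodic acid hydrates the epoxide and then performs two Malaprade cleavages (C6–C7 diol and C7–C8 α-hydroxy ketone), so the former verbenone bridgehead carbon leaves as formic acid, C6 becomes the aldehyde and C8 the acid, while the isolated alkenes are inert.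

Step 6
Reactants: 8 (3R,4R)-3-ethenyl-4-formyl-3,5-dimethylhex-5-enoic acid
Product: 9 S-ethyl (3R,4R)-3-ethenyl-4-formyl-3,5-dimethylhex-5-enethioate
Conditions: EtSH, EDC·HCl, DMAP (cat.), CH2Cl2, 0 °C
Reagents that add atoms: ethanethiol, CCS
Why: Carbodiimide thioesterification stores C8 as a thioester that tolerates the chromium chemistry of step 7 and can later be reduced to the aldehyde beside an enoate.

Step 7
Reactants: 9 S-ethyl (3R,4R)-3-ethenyl-4-formyl-3,5-dimethylhex-5-enethioate; 10 ethyl (E)-3-iodo-2-methylprop-2-enoate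
Product: 11 ethyl (2E,4R,5R,6R)-6-ethenyl-8-(ethylsulfanyl)-4-hydroxy-2,6-dimethyl-8-oxo-5-(prop-1-en-2-yl)oct-2-enoate
Conditions: CrCl2 (4 equiv), NiCl2 (1 mol %), DMSO, rt
Reagents that add atoms: none
Why: Nozaki–Hiyama–Kishi coupling adds the alkenylchromium reagent (E geometry retained, so no lactonisation) only to the aldehyde, and Felkin–Anh attack anti to the quaternary C10 with the isopropenyl group inside sets the C6 carbinol.

Step 8
Reactants: 11 ethyl (2E,4R,5R,6R)-6-ethenyl-8-(ethylsulfanyl)-4-hydroxy-2,6-dimethyl-8-oxo-5-(prop-1-en-2-yl)oct-2-enoate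
Product: 12 4-O-triethylsilyl ether of 11
Conditions: Et3SiOTf, 2,6-lutidine, CH2Cl2, −78 °C
Reagents that add atoms: triethylsilyl triflate, CC[Si](CC)(CC)OS(=O)(=O)C(F)(F)F
Why: Silylation of the hindered allylic alcohol keeps O6 masked until the cyclohexane exists and marks it as different from the later O8.

Step 9
Reactants: 12 4-O-triethylsilyl ether of 11
Product: 13 ethyl (2E,4R,5R,6R)-6-ethenyl-2,6-dimethyl-8-oxo-5-(prop-1-en-2-yl)-4-(triethylsilyloxy)oct-2-enoate
Conditions: i-Bu2AlH (1.1 equiv), CH2Cl2, −78 °C; then aq. potassium sodium tartrate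
Reagents that add atoms: none
Why: Hydride reduction of a thioester with i-Bu2AlH stops at the aldehyde through a stable hemithioacetal aluminate and is faster than reduction of the conjugated ethyl ester.

Step 10
Reactants: 13 ethyl (2E,4R,5R,6R)-6-ethenyl-2,6-dimethyl-8-oxo-5-(prop-1-en-2-yl)-4-(triethylsilyloxy)oct-2-enoate
Product: 14 ethyl 8α-hydroxy-6α-(triethylsilyloxy)elema-1,3-dien-12-oate (C11 epimers)
Conditions: SmI2 (2.5 equiv), t-BuOH (2 equiv), THF, −78 → −20 °C
Reagents that add atoms: none
Why: SmI2 reduces the aldehyde to a ketyl radical that adds to C7, the β-carbon of the (E)-2-methyl-2-enoate, and the α-ester radical is reduced by a second SmI2 to a trivalent samarium enolate that t-BuOH protonates. The closest known reaction type is the SmI2-mediated ketyl–olefin (aldehyde–enoate) reductive cyclisation. The only ring closed is the cyclohexane C5–C10, by 6-exo-trig radical closure of C7–C8, and it is closed before the lactone so that the trans fusion is not excluded by a planar butenolide. C7 and C8 are set by a chair transition state in which the C5 substituent, the C6 silyloxy group and the enoate are equatorial and the ketyl oxygen is pseudo-equatorial and anti to the acceptor, which places H7 trans to both H6 and H8 with the C10 methyl as the only axial group. C11 arises from unselective enolate protonation and is corrected in step 12. The step needs ketyl formation ahead of enoate reduction and attack at C7 only, which the faster reduction of the aldehyde, the enoate as the only polarity-matched acceptor (vinyl and isopropenyl are unactivated) and the poor leaving-group ability of the γ-silyloxy group should secure.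

Step 11
Reactants: 14 ethyl 8α-hydroxy-6α-(triethylsilyloxy)elema-1,3-dien-12-oate (C11 epimers)
Product: 15 ethyl 8α-(tert-butyldimethylsilyloxy)-6α-(triethylsilyloxy)elema-1,3-dien-12-oate (C11 epimers)
Conditions: t-BuMe2SiOTf, 2,6-lutidine, CH2Cl2, 0 °C
Reagents that add atoms: tert-butyldimethylsilyl triflate, CC(C)(C)[Si](C)(C)OS(=O)(=O)C(F)(F)F
Why: Silylation of the new secondary alcohol blocks O8 so that only O6 can lactonise in step 12.

Step 12
Reactants: 15 ethyl 8α-(tert-butyldimethylsilyloxy)-6α-(triethylsilyloxy)elema-1,3-dien-12-oate (C11 epimers)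
Product: 17 8α-(tert-butyldimethylsilyloxy)-11βH-elema-1,3-dien-12,6α-olide, via hydroxy ester 16 (not isolated)
Conditions: PPTS, EtOH, rt; then KOt-Bu (0.2 equiv), THF, 0 °C → rt
Reagents that add atoms: none
Why: Acid-catalysed ethanolysis removes the triethylsilyl ether selectively, and catalytic alkoxide then closes the trans-fused γ-lactone on O6 (lactonisation) and equilibrates C11 through the lactone enolate to the more stable 11α-methyl epimer, which is cis to H7 and turned away from C8.

Step 13
Reactants: 17 8α-(tert-butyldimethylsilyloxy)-11βH-elema-1,3-dien-12,6α-olide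
Product: 18 8α-hydroxy-11βH-elema-1,3-dien-12,6α-olide
Conditions: HF·pyridine, pyridine, THF, 0 °C → rt
Reagents that add atoms: none
Why: Fluoride desilylation in a buffered acidic medium frees O8 without forming the alkoxide that could move the lactone from O6 to O8.

Step 14
Reactants: 19 methyl (S)-2-(2,2-dimethyl-1,3-dioxolan-4-yl)acetate
Product: 22 methyl (S)-2-(2,2-dimethyl-1,3-dioxolan-4-yl)prop-2-enoate, via Mannich base 20 (not isolated), via ammonium iodide 21 (not isolated)
Conditions: LiN(i-Pr)2, THF, −78 °C; CH2=NMe2+ I−; then MeI, MeOH, rt; then aq. NaHCO3, CH2Cl2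
Reagents that add atoms: N,N-dimethylmethyleneiminium iodide, C=[N+](C)C.[I-]
Why: Ester α-methylenation by Mannich reaction of the lithium enolate, N-methylation and Hofmann-type elimination, in which trapping at −78 °C should outrun β-elimination of the dioxolane oxygen and the stereocentre is not involved.

Step 15
Reactants: 22 methyl (S)-2-(2,2-dimethyl-1,3-dioxolan-4-yl)prop-2-enoate
Product: 23 (S)-2-(2,2-dimethyl-1,3-dioxolan-4-yl)prop-2-enoic acid
Conditions: LiOH, THF/H2O, 0 °C; then cold 1 M HCl to pH 4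
Reagents that add atoms: lithium hydroxide, [Li+].[OH-]
Why: Saponification of the methyl ester at 0 °C followed by mild acidification leaves the acetonide and the allylic stereocentre intact.

Step 16
Reactants: 18 8α-hydroxy-11βH-elema-1,3-dien-12,6α-olide; 23 (S)-2-(2,2-dimethyl-1,3-dioxolan-4-yl)prop-2-enoic acid
Product: 25 8α-[(S)-2-(2,2-dimethyl-1,3-dioxolan-4-yl)prop-2-enoyloxy]-11βH-elema-1,3-dien-12,6α-olide, via mixed anhydride 24 (not isolated)
Conditions: 2,4,6-Cl3C6H2COCl, Et3N, THF, rt; then 18, DMAP, PhMe, 0 °C → rt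
Reagents that add atoms: none
Why: Yamaguchi esterification acylates the hindered equatorial C8 alcohol through the mixed anhydride under mild conditions in which the neutral alcohol should not translactonise.

Step 17
Reactants: 25 8α-[(S)-2-(2,2-dimethyl-1,3-dioxolan-4-yl)prop-2-enoyloxy]-11βH-elema-1,3-dien-12,6α-olide
Product: 26 15-hydroxy derivative of 25
Conditions: SeO2 (0.5 equiv), t-BuOOH, CH2Cl2, 0 °C → rt
Reagents that add atoms: selenium dioxide, O=[Se]=O; tert-butyl hydroperoxide, CC(C)(C)OO
Why: Selenium dioxide allylic hydroxylation (ene reaction, then 2,3-sigmatropic shift) should oxidise the methyl of the isopropenyl group, the only electron-rich alkene with an accessible allylic hydrogen, since the vinyl group has none, the acrylate is electron-poor and C5–H is shielded by the quaternary C10.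

Step 18
Reactants: 26 15-hydroxy derivative of 25
Product: 27 15-hydroxy-8α-[(3S)-3,4-dihydroxy-2-methylidenebutanoyloxy]-11βH-elema-1,3-dien-12,6α-olide
Conditions: AcOH/H2O (4:1), 40 °C
Reagents that add atoms: none
Why: Mild acid hydrolysis of the acetonide releases the side-chain diol without base, which avoids acyl transfer and lactone migration.

**Compound list**

1 | (1S,5S)-(−)-verbenone | CC1=CC(=O)[C@H]2C[C@@H]1C2(C)C | starting material
2 | vinylmagnesium bromide | C=C[Mg]Br | starting material
3 | (1S,4R,5R)-4-ethenyl-4,6,6-trimethylbicyclo[3.1.1]heptan-2-one | C=C[C@@]1(C)CC(=O)[C@H]2C[C@@H]1C2(C)C | intermediate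
4 | (4R,5R)-5-ethenyl-5-methyl-4-(prop-1-en-2-yl)cyclohex-1-en-1-yl acetate | C=C[C@@]1(C)CC(OC(C)=O)=CC[C@@H]1C(C)=C | intermediate (not isolated)
5 | (3R,4R)-3-ethenyl-3-methyl-4-(prop-1-en-2-yl)cyclohexan-1-one | C=C[C@@]1(C)CC(=O)CC[C@@H]1C(C)=C | intermediate
6 | (4R,5R)-5-ethenyl-5-methyl-4-(prop-1-en-2-yl)cyclohex-2-en-1-one | C=C[C@@]1(C)CC(=O)C=C[C@@H]1C(C)=C | intermediate
7 | 2,3-epoxide of 6, oxygen anti to the isopropenyl group | C=C[C@@]1(C)CC(=O)[C@H]2O[C@H]2[C@@H]1C(C)=C | intermediate
8 | (3R,4R)-3-ethenyl-4-formyl-3,5-dimethylhex-5-enoic acid | C=C[C@@](C)(CC(=O)O)[C@H](C=O)C(C)=C | intermediate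
9 | S-ethyl (3R,4R)-3-ethenyl-4-formyl-3,5-dimethylhex-5-enethioate | C=C[C@@](C)(CC(=O)SCC)[C@H](C=O)C(C)=C | intermediate
10 | ethyl (E)-3-iodo-2-methylprop-2-enoate | CCOC(=O)/C(C)=C/I | starting material
11 | ethyl (2E,4R,5R,6R)-6-ethenyl-8-(ethylsulfanyl)-4-hydroxy-2,6-dimethyl-8-oxo-5-(prop-1-en-2-yl)oct-2-enoate | C=C[C@@](C)(CC(=O)SCC)[C@H]([C@H](O)/C=C(\C)C(=O)OCC)C(C)=C | intermediate
12 | 4-O-triethylsilyl ether of 11 | C=C[C@@](C)(CC(=O)SCC)[C@H]([C@H](O[Si](CC)(CC)CC)/C=C(\C)C(=O)OCC)C(C)=C | intermediate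
13 | ethyl (2E,4R,5R,6R)-6-ethenyl-2,6-dimethyl-8-oxo-5-(prop-1-en-2-yl)-4-(triethylsilyloxy)oct-2-enoate | C=C[C@@](C)(CC=O)[C@H]([C@H](O[Si](CC)(CC)CC)/C=C(\C)C(=O)OCC)C(C)=C | intermediate
14 | ethyl 8α-hydroxy-6α-(triethylsilyloxy)elema-1,3-dien-12-oate (5αH,6βH,7αH,8βH,10β-methyl; C11 epimers) | C=C[C@@]1(C)C[C@@H](O)[C@H](C(C)C(=O)OCC)[C@@H](O[Si](CC)(CC)CC)[C@@H]1C(C)=C | intermediate
15 | ethyl 8α-(tert-butyldimethylsilyloxy)-6α-(triethylsilyloxy)elema-1,3-dien-12-oate (C11 epimers) | C=C[C@@]1(C)C[C@@H](O[Si](C)(C)C(C)(C)C)[C@H](C(C)C(=O)OCC)[C@@H](O[Si](CC)(CC)CC)[C@@H]1C(C)=C | intermediate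
16 | ethyl 8α-(tert-butyldimethylsilyloxy)-6α-hydroxyelema-1,3-dien-12-oate (C11 epimers) | C=C[C@@]1(C)C[C@@H](O[Si](C)(C)C(C)(C)C)[C@H](C(C)C(=O)OCC)[C@@H](O)[C@@H]1C(C)=C | intermediate (not isolated)
17 | 8α-(tert-butyldimethylsilyloxy)-11βH-elema-1,3-dien-12,6α-olide | C=C[C@@]1(C)C[C@@H](O[Si](C)(C)C(C)(C)C)[C@H]2[C@@H](OC(=O)[C@@H]2C)[C@@H]1C(C)=C | intermediate
18 | 8α-hydroxy-11βH-elema-1,3-dien-12,6α-olide | C=C[C@@]1(C)C[C@@H](O)[C@H]2[C@@H](OC(=O)[C@@H]2C)[C@@H]1C(C)=C | intermediate
19 | methyl (S)-2-(2,2-dimethyl-1,3-dioxolan-4-yl)acetate | COC(=O)C[C@H]1COC(C)(C)O1 | starting material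
20 | methyl 3-(dimethylamino)-2-[(S)-2,2-dimethyl-1,3-dioxolan-4-yl]propanoate (C2 epimers) | COC(=O)C(CN(C)C)[C@H]1COC(C)(C)O1 | intermediate (not isolated)
21 | [2-((S)-2,2-dimethyl-1,3-dioxolan-4-yl)-3-methoxy-3-oxopropyl]trimethylammonium iodide | COC(=O)C(C[N+](C)(C)C)[C@H]1COC(C)(C)O1.[I-] | intermediate (not isolated)
22 | methyl (S)-2-(2,2-dimethyl-1,3-dioxolan-4-yl)prop-2-enoate | C=C(C(=O)OC)[C@H]1COC(C)(C)O1 | intermediate
23 | (S)-2-(2,2-dimethyl-1,3-dioxolan-4-yl)prop-2-enoic acid | C=C(C(=O)O)[C@H]1COC(C)(C)O1 | intermediate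
24 | mixed anhydride of 23 with 2,4,6-trichlorobenzoic acid | C=C(C(=O)OC(=O)c1c(Cl)cc(Cl)cc1Cl)[C@H]1COC(C)(C)O1 | intermediate (not isolated)
25 | 8α-[(S)-2-(2,2-dimethyl-1,3-dioxolan-4-yl)prop-2-enoyloxy]-11βH-elema-1,3-dien-12,6α-olide | C=C[C@@]1(C)C[C@@H](OC(=O)C(=C)[C@H]3COC(C)(C)O3)[C@H]2[C@@H](OC(=O)[C@@H]2C)[C@@H]1C(C)=C | intermediate
26 | 15-hydroxy-8α-[(S)-2-(2,2-dimethyl-1,3-dioxolan-4-yl)prop-2-enoyloxy]-11βH-elema-1,3-dien-12,6α-olide | C=C[C@@]1(C)C[C@@H](OC(=O)C(=C)[C@H]3COC(C)(C)O3)[C@H]2[C@@H](OC(=O)[C@@H]2C)[C@@H]1C(=C)CO | intermediate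
27 | 15-hydroxy-8α-[(3S)-3,4-dihydroxy-2-methylidenebutanoyloxy]-11βH-elema-1,3-dien-12,6α-olide | C=C[C@@]1(C)C[C@@H](OC(=O)C(=C)[C@H](O)CO)[C@H]2[C@@H](OC(=O)[C@@H]2C)[C@@H]1C(=C)CO | target

**Totals and risks**

Total step count: 18. Longest linear sequence: 16 steps (steps 1–13 and 16–18); steps 14–15 make the side-chain acid.

Steps most likely to fail:

Step 17. The late allylic hydroxylation may over-oxidise to the enal, attack the tertiary allylic C5–H, or stall on a hindered substrate. The fallback sets out from 25 and returns at 26. Ene-type allylic chlorination (Ca(OCl)2, solid CO2, CH2Cl2/H2O, 0 °C) should give the 15-chloro analogue of 25 F1. Silver-assisted hydrolysis (AgNO3, 2,6-lutidine, aqueous acetone) then passes through a 2-substituted allyl cation whose two termini are equivalent, so only 26 can form.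

Step 10. The ketyl may be reduced further to the primary alcohol or dimerise before it cyclises, or the closure may show poor trans control at C7/C8. The fallback sets out from 13 and returns at 14. Decatungstate-photocatalysed hydroacylation ((n-Bu4N)4W10O32, 365 nm, MeCN) abstracts the aldehydic hydrogen, and the acyl radical closes 6-exo onto the enoate to give ethyl 8-oxo-6α-(triethylsilyloxy)elema-1,3-dien-12-oate F2. Reduction of this ketone under thermodynamic control (SmI2, MeOH, THF, 0 °C) should give the equatorial alcohol 14; a small hydride is avoided because the axial C10 methyl blocks axial attack.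

Step 7. Facial selectivity in the addition to the α-branched aldehyde may be poor, so that the C6 epimer forms beside 11. The fallback sets out from 9 and returns at 11. The separated ethyl (2E,4S,5R,6R) epimer of 11 F3 is inverted by Mitsunobu esterification (ClCH2CO2H, PPh3, DIAD, PhMe) to the 4R chloroacetate of 11 F4. The chloroacetate is then removed with thiourea and NaHCO3 in EtOH, which leaves the thioester and the enoate intact.

Further compounds
F1 | step 17 | 15-chloro-8α-[(S)-2-(2,2-dimethyl-1,3-dioxolan-4-yl)prop-2-enoyloxy]-11βH-elema-1,3-dien-12,6α-olide | C=C[C@@]1(C)C[C@@H](OC(=O)C(=C)[C@H]3COC(C)(C)O3)[C@H]2[C@@H](OC(=O)[C@@H]2C)[C@@H]1C(=C)CCl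
F2 | step 10 | ethyl 8-oxo-6α-(triethylsilyloxy)elema-1,3-dien-12-oate (C11 epimers) | C=C[C@@]1(C)CC(=O)[C@H](C(C)C(=O)OCC)[C@@H](O[Si](CC)(CC)CC)[C@@H]1C(C)=C
F3 | step 7 | ethyl (2E,4S,5R,6R)-6-ethenyl-8-(ethylsulfanyl)-4-hydroxy-2,6-dimethyl-8-oxo-5-(prop-1-en-2-yl)oct-2-enoate | C=C[C@@](C)(CC(=O)SCC)[C@H]([C@@H](O)/C=C(\C)C(=O)OCC)C(C)=C
F4 | step 7 | ethyl (2E,4R,5R,6R)-4-(chloroacetoxy)-6-ethenyl-8-(ethylsulfanyl)-2,6-dimethyl-8-oxo-5-(prop-1-en-2-yl)oct-2-enoate | C=C[C@@](C)(CC(=O)SCC)[C@H]([C@H](OC(=O)CCl)/C=C(\C)C(=O)OCC)C(C)=C
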